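**Retrosynthetic overview**
- The target is the O3-monoacetate of an anti-1,3-diol, (3S,5S)-ArCH2CH2–CH(OAc)–CH2–CH(OH)–C5H11 (Ar = 3,4-dimethoxyphenyl). The last step only frees O5 from a silyl ether.
- Key disconnection C2–C3. C3 carries the acetoxy oxygen and lies between two CH2 groups (C2 and C4), so it is an aldehyde carbon in disguise. Aldehyde plus acetyl bromide gives a 1-bromoalkyl acetate as both C–Br epimers; its acetoxy group stabilises a radical at C3 and binds nickel through its C=O.
- A chiral nickel catalyst couples this epimer mixture stereoconvergently with the 2-arylethylzinc bromide. One operation makes the C2–C3 bond, sets C3 and leaves the acetyl group on O3 only.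
- C5 comes from Noyori hydrogenation of methyl 3-oxooctanoate. No ring is formed at any stage; the only ring, the 3,4-dimethoxybenzene ring, is bought in the phenethyl bromide.

Key step: step 5

Assumption: the (S,S) antipode of the bis(oxazoline) ligand is taken as the one that gives the (3S) acetate; the sense of induction is set by the catalyst, so the (R,R) ligand would be used instead, with nothing else changed, should a model coupling show the opposite sense.

**Step 1**
Reactants: 1 methyl 3-oxooctanoate
Product: 2 methyl (S)-3-hydroxyoctanoate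
Conditions: H2 (50 atm), RuCl2[(S)-BINAP] (0.1 mol %), MeOH, 50 °C
Reagents that add atoms: none
Why: Noyori asymmetric hydrogenation of a β-keto ester, in which the (S)-BINAP–Ru catalyst reduces one face of the chelated ketone and should set the carbinol centre (C5 of the target) as S, as it does for simple 3-oxoalkanoates.

**Step 2**
Reactants: 2 methyl (S)-3-hydroxyoctanoate
Product: 3 methyl (S)-3-[(tert-butyldimethylsilyl)oxy]octanoate
Conditions: TBSCl (1.2 equiv), imidazole (2.5 equiv), DMF, rt
Reagents that add atoms: tert-butyldimethylsilyl chloride, CC(C)(C)[Si](C)(C)Cl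
Why: Standard silylation of a secondary alcohol (TBSCl/imidazole), chosen because the silyl ether does not bind nickel and offers no weak C–H bond to the C3 radical of the key step.

**Step 3**
Reactants: 3 methyl (S)-3-[(tert-butyldimethylsilyl)oxy]octanoate
Product: 4 (S)-3-[(tert-butyldimethylsilyl)oxy]octanal
Conditions: DIBAL-H (1.1 equiv), CH2Cl2, −78 °C; MeOH, then aq. Rochelle salt
Reagents that add atoms: none
Why: Partial reduction of an ester with DIBAL-H, in which the tetrahedral aluminium hemiacetal persists at −78 °C and gives the aldehyde only on work-up, without touching the stereocentre.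

**Step 4**
Reactants: 5 4-(2-bromoethyl)-1,2-dimethoxybenzene
Product: 6 [2-(3,4-dimethoxyphenyl)ethyl]zinc bromide (titrated DMA solution, used as such)
Conditions: Zn dust (1.5 equiv), I2 (5 mol %), DMA, 70 °C
Reagents that add atoms: zinc, [Zn]
Why: Direct insertion of iodine-activated zinc into a primary alkyl bromide in a polar amide solvent, which should give a stable alkylzinc halide that tolerates the aryl ethers.

**Step 5**
Reactants: 4 (S)-3-[(tert-butyldimethylsilyl)oxy]octanal; 6 [2-(3,4-dimethoxyphenyl)ethyl]zinc bromide
Product: 8 (3S,5S)-5-[(tert-butyldimethylsilyl)oxy]-1-(3,4-dimethoxyphenyl)decan-3-yl acetate, via bromoacetate 7 (not isolated)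
Conditions: (i) AcBr (1.0 equiv), CH2Cl2, −20 → 0 °C (0.5 mol % ZnBr2 if sluggish), evaporate; (ii) NiBr2·glyme (10 mol %), (S,S)-Ph-BOX (12 mol %), 6 (1.3 equiv), THF/DMA, −20 °C
Reagents that add atoms: acetyl bromide, CC(=O)Br
Why: Proposed new method: acetyl bromide adds across the C=O of 4 to give the 1-bromoalkyl acetate 7 as both C–Br epimers, a chiral Ni(I) species abstracts bromine from either epimer to give the same planar α-acetoxyalkyl radical at C3, the arylethyl group passes from zinc to nickel, and radical capture followed by C(sp3)–C(sp3) reductive elimination forms the C2–C3 bond, so that a stereorandom C–Br centre is funnelled into one C–O configuration. The closest known reaction types are the nickel/bis(oxazoline)-catalysed enantioconvergent alkyl–alkyl coupling of racemic 1-bromoalkyl esters (from aldehyde and acyl bromide) with alkylnickel species made from olefin and hydrosilane, and the nickel-catalysed enantioconvergent Negishi alkylation of racemic α-phthalimidoalkyl chlorides with alkylzinc halides; the new element is the pairing of a 1-bromoalkyl ester with an alkylzinc halide, needed because a nickel hydride would add to 3,4-dimethoxystyrene at the benzylic carbon. No ring is closed. The new C3 stereocentre (S) should be set by the chiral ligand on nickel, with the acetoxy C=O as the coordinating group, and not by the C5 centre, which is insulated by the C4 methylene and carries a non-coordinating silyl ether. The step needs catalyst control of the C3 configuration, chemoselectivity over uncatalysed ionisation of 7 and over β-hydride loss to the enol acetate, and survival of the silyl ether; low temperature, the polar THF/DMA medium and the absence of a leaving group on C2 or C4 and of weak C–H bonds near C3 should secure these. The same operation leaves the acetyl group on O3 alone, which solves the differentiation of the two hydroxyls of the anti-1,3-diol.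

**Step 6**
Reactants: 8 (3S,5S)-5-[(tert-butyldimethylsilyl)oxy]-1-(3,4-dimethoxyphenyl)decan-3-yl acetate
Product: 9 (3S,5S)-1-(3,4-dimethoxyphenyl)-5-hydroxydecan-3-yl acetate
Conditions: HF·pyridine, pyridine, THF, 0 °C → rt
Reagents that add atoms: none
Why: Fluoride-mediated Si–O cleavage under buffered, mildly acidic conditions, under which neither acetate hydrolysis nor base-catalysed O3→O5 acetyl migration is expected and no stereocentre is touched.

**Compound list**
1 | methyl 3-oxooctanoate | CCCCCC(=O)CC(=O)OC | starting material
2 | methyl (S)-3-hydroxyoctanoate | CCCCC[C@H](O)CC(=O)OC | intermediate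
3 | methyl (S)-3-[(tert-butyldimethylsilyl)oxy]octanoate | CCCCC[C@H](O[Si](C)(C)C(C)(C)C)CC(=O)OC | intermediate
4 | (S)-3-[(tert-butyldimethylsilyl)oxy]octanal | CCCCC[C@H](O[Si](C)(C)C(C)(C)C)CC=O | intermediate
5 | 4-(2-bromoethyl)-1,2-dimethoxybenzene | COc1ccc(CCBr)cc1OC | starting material
6 | [2-(3,4-dimethoxyphenyl)ethyl]zinc bromide | COc1ccc(CC[Zn]Br)cc1OC | intermediate
7 | (3S)-1-bromo-3-[(tert-butyldimethylsilyl)oxy]octyl acetate, mixture of C1 epimers | CCCCC[C@H](O[Si](C)(C)C(C)(C)C)CC(Br)OC(C)=O | intermediate
8 | (3S,5S)-5-[(tert-butyldimethylsilyl)oxy]-1-(3,4-dimethoxyphenyl)decan-3-yl acetate | CCCCC[C@H](O[Si](C)(C)C(C)(C)C)C[C@H](CCc1ccc(OC)c(OC)c1)OC(C)=O | intermediate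
9 | (3S,5S)-1-(3,4-dimethoxyphenyl)-5-hydroxydecan-3-yl acetate | CCCCC[C@H](O)C[C@H](CCc1ccc(OC)c(OC)c1)OC(C)=O | target

**Totals**
Total step count: 6. Longest linear sequence: 5 steps (steps 1, 2, 3, 5, 6).

**Steps most likely to fail**

Step 5. The risks are that uncatalysed ionisation of the bromoacetate and direct alkylation by the zinc reagent outrun the nickel cycle, that the ligand controls the C3 configuration poorly against the resident C5 centre, that β-hydride loss gives the enol acetate, or that the silyl ether is lost by acylative cleavage while the bromoacetate forms. The fallback uses known chemistry and joins the same two halves at the same bond; it sets out from 4 and comes back at 8.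
- The lithium acetylide of commercial 4-ethynyl-1,2-dimethoxybenzene (n-BuLi, THF, −78 °C) would add to 4 to give (3RS,5S)-5-[(tert-butyldimethylsilyl)oxy]-1-(3,4-dimethoxyphenyl)dec-1-yn-3-ol F1 as a mixture of C3 epimers.
- Buffered Dess–Martin oxidation would give the ynone (5S)-5-[(tert-butyldimethylsilyl)oxy]-1-(3,4-dimethoxyphenyl)dec-1-yn-3-one F2.
- Noyori asymmetric transfer hydrogenation (RuCl[(R,R)-TsDPEN](p-cymene), i-PrOH, rt), which by analogy with simple alkynyl ketones should deliver the R carbinol, would give (3R,5S)-5-[(tert-butyldimethylsilyl)oxy]-1-(3,4-dimethoxyphenyl)dec-1-yn-3-ol F3 under catalyst control.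
- Hydrogenation of the triple bond (H2, Pd/C, EtOAc, trace Et3N) would give (3S,5S)-5-[(tert-butyldimethylsilyl)oxy]-1-(3,4-dimethoxyphenyl)decan-3-ol F4.
- Acetylation (Ac2O, DMAP, pyridine) would then give 8.

Step 6. The risks are migration of the acetyl group from O3 to the freed O5 through the six-membered ortho-acid intermediate, and partial loss of the acetate during desilylation. The fallback replaces the silyl ether with a benzyl ether removed by neutral hydrogenolysis; it sets out from 2 and comes back at 9.
- Benzylation of 2 under acid catalysis (benzyl 2,2,2-trichloroacetimidate, cat. TfOH, cyclohexane/CH2Cl2) would give methyl (S)-3-(benzyloxy)octanoate F5.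
- DIBAL-H at −78 °C would give (S)-3-(benzyloxy)octanal F6.
- Acetyl bromide would give the bromoacetate (3S)-3-(benzyloxy)-1-bromooctyl acetate F7, not isolated, and the nickel-catalysed coupling with 6 under the conditions of step 5 would give (3S,5S)-5-(benzyloxy)-1-(3,4-dimethoxyphenyl)decan-3-yl acetate F8.
- Hydrogenolysis (H2, Pd/C, EtOAc) would free O5 and give 9 without acid, base or fluoride.

Step 3. The risks are over-reduction to the primary alcohol and β-elimination of silanol from the aldehyde during work-up or chromatography. The fallback separates reduction and oxidation; it sets out from 3 and comes back at 4.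
- Full reduction of 3 (LiBH4, THF/MeOH, 0 °C → rt) would give (S)-3-[(tert-butyldimethylsilyl)oxy]octan-1-ol F9.
- Buffered Dess–Martin oxidation (NaHCO3, CH2Cl2) would give 4, used crude in step 5.

**Further compounds**
F1 | step 5 | (3RS,5S)-5-[(tert-butyldimethylsilyl)oxy]-1-(3,4-dimethoxyphenyl)dec-1-yn-3-ol | CCCCC[C@H](O[Si](C)(C)C(C)(C)C)CC(O)C#Cc1ccc(OC)c(OC)c1
F2 | step 5 | (5S)-5-[(tert-butyldimethylsilyl)oxy]-1-(3,4-dimethoxyphenyl)dec-1-yn-3-one | CCCCC[C@H](O[Si](C)(C)C(C)(C)C)CC(=O)C#Cc1ccc(OC)c(OC)c1
F3 | step 5 | (3R,5S)-5-[(tert-butyldimethylsilyl)oxy]-1-(3,4-dimethoxyphenyl)dec-1-yn-3-ol | CCCCC[C@H](O[Si](C)(C)C(C)(C)C)C[C@H](C#Cc1ccc(OC)c(OC)c1)O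
F4 | step 5 | (3S,5S)-5-[(tert-butyldimethylsilyl)oxy]-1-(3,4-dimethoxyphenyl)decan-3-ol | CCCCC[C@H](O[Si](C)(C)C(C)(C)C)C[C@H](CCc1ccc(OC)c(OC)c1)O
F5 | step 6 | methyl (S)-3-(benzyloxy)octanoate | CCCCC[C@H](OCc1ccccc1)CC(=O)OC
F6 | step 6 | (S)-3-(benzyloxy)octanal | CCCCC[C@H](OCc1ccccc1)CC=O
F7 | step 6 | (3S)-3-(benzyloxy)-1-bromooctyl acetate, mixture of C1 epimers | CCCCC[C@H](OCc1ccccc1)CC(Br)OC(C)=O
F8 | step 6 | (3S,5S)-5-(benzyloxy)-1-(3,4-dimethoxyphenyl)decan-3-yl acetate | CCCCC[C@H](OCc1ccccc1)C[C@H](CCc1ccc(OC)c(OC)c1)OC(C)=O
F9 | step 3 | (S)-3-[(tert-butyldimethylsilyl)oxy]octan-1-ol | CCCCC[C@H](O[Si](C)(C)C(C)(C)C)CCO
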